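## Analysis of the target

- The target is a cis-fused decalin joined through a ketone at C1 to C3 of an N-unsubstituted maleimide, whose C4 carries an (S)-oct-1-en-3-yl group. The decalin is numbered as a naphthalene: C1 acyl-bearing, C2 methyl, C3=C4, C4a hydroxyl, C6 carboxylic acid, C8 methyl, C8a hydrogen.
- The decalin holds six stereocentres, (1S,2R,4aR,6R,8S,8aR). Calling the face of the C8a hydrogen the lower face: the C4a hydroxyl and the C1 acyl group are also on the lower face, while the C2 methyl, the C8 methyl and the C6 carboxyl are on the upper face.
- It follows that the ring fusion is cis, the C8 methyl is cis to the C8a–C1 bond, the C6 carboxyl is cis to the C8 methyl (both equatorial on ring B), and the C1 acyl group is trans to the C2 methyl.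
- The seventh stereocentre, in the side chain, is remote and cannot be relayed from the decalin.
- Sensitive groups are the tertiary allylic alcohol at C4a, the 3-acylmaleimide (a strong Michael acceptor, opened by hydroxide and amines), and C1, which is α to the ketone. The side-chain methine becomes allylic and vinylogously α to an imide carbonyl as soon as the maleimide double bond exists.
- C1 is the hardest centre. Equilibration cannot be trusted, because an equatorial acyl group meets the C8 methyl in a peri (syn-pentane) contact while the axial epimer is syn-axial to C5. A reagent that approaches C1 from the open lower face puts hydrogen, not carbon, on that face.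
- Further difficulties are the oxygen at the ring fusion, two carboxyl-level carbons (C1 and C6) that must be told apart, and a base-labile end group.
- The strategy rests on ring B. A C8 methyl cis to the C8a–C1 bond, a C6 that can carry an enol ether, and a cis fusion are the marks of an endo Diels–Alder adduct of (E)-2-silyloxypenta-1,3-diene with the unsubstituted alkene (C4a=C8a) of a 2-methylquinone monoketal whose free carbonyl becomes C1.

## Retrosynthetic reasoning

**Maleimide double bond (33 to 31).** The last bond made is the C3=C4 double bond of the maleimide, so 33 is traced through selenide 32 to succinimide 31. Only this double bond makes the side-chain methine acidic; in 31 it is merely β to the carbonyls. The forward step must dehydrogenate without base and leave nothing to deprotect afterwards.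

**Ketone carbon to imide carbon (31 to 19 and 27).** The bond between the ketone carbon and the imide ring is cut next, going back through 30, 29 and 28 to aldehyde 19 and imide 27. This is the most convergent cut: it separates the decalin from the side chain with its remote stereocentre. It also places the most reactive electrophile, an aldehyde, at the most hindered carbon. Forward, the enolate of 27 must form at its CH2 group and add to 19 without epimerising C1. The N-benzyl group is removed at 28 to 29, before a β-dicarbonyl exists, and the silicon groups leave together at 30 to 31.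

**Side-chain stereocentre (27 to 21 and 22).** Imide 27 is traced through 26 and 25 to malonate 23 and chloroacetamide 24, and 23 to carbonate 21 and malonate 22 by cutting the bond between the stereocentre and the malonate carbon. An iridium-catalysed allylic alkylation gives exactly the branched oct-1-en-3-yl pattern, with catalyst-controlled configuration, from a linear achiral carbonate made from alcohol 20. The malonate carbon ends as C4 of the maleimide.

**C3=C4 alkene (19 to 16).** Aldehyde 19 comes from bis-silyl ether 18, and 18 from enol triflate 17 and ketone 16. The C4 oxygen is inherited from the monoketal, and because C4a is quaternary in 16 the ketone can enolise in one direction only.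

**C1 configuration (16 to 13).** Ketone 16 is traced through alcohol 15 and aldehyde 14 to spiro-oxirane 13, cutting the C1–H bond. Every intermolecular delivery of hydrogen to C1 would come from the lower face and give the wrong epimer. A 1,2-hydride shift anti to the departing oxirane oxygen instead turns a lower-face oxygen into a lower-face carbon substituent.

**Two oxygens from one face (13 to 10).** Both C–O bonds of 13, at C4a and at C1, are traced through 12 to alkenes: the enol ether and the exocyclic methylene of 11, which comes from ketone 10. One oxidant, attacking twice from the lower face, sets the cis ring fusion and the oxirane configuration.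

**Ring substituents (10 to 5).** Ketone 10 is traced through 9, 8, 7 and 6 to adduct 5. The C1 methylene comes from the C1 ketone, the C2 and C6 hydrogens from one hydrogenation, and the C6 carboxyl carbon from carbonylation of the enol triflate made from the silyl enol ether. The order keeps C4 as a ketal until C1 is no longer a carbonyl.

**Ring B (5 to 2 and 4).** Cutting C4a–C5 and C8–C8a opens ring B to monoketal 2 and diene 4. This is the one step that makes two skeletal bonds and three stereocentres at once, under catalyst control.

**Building blocks.** Monoketal 2 comes from phenol 1 by oxidative dearomatisation, and diene 4 from enone 3 by silylation.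

## Alternatives that were turned down

**Alternative 1:** The cut is C1–C2, with C4 reconnected to a carboxyl oxygen, so that ring A results from a ring-contracting Ireland–Claisen rearrangement.
- Forward step: the precursor of A1 is a lactone in which C1 (also carrying a tert-butoxycarbonyl group) and the allylic carbinol carbon C4 are tied through the ester. Its silyl ketene acetal undergoes a [3,3] shift that forms C1–C2, breaks C4–O and leaves C3=C4. The silyl carboxylate left on C1, now geminal to the tert-butyl ester, is lost as CO2 to give the cis-decalin tert-butyl ester A1.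
- For it: C3=C4, the C4a ether and the C1 carboxyl carbon are all present after one pericyclic event, and C2 is set by chirality transfer from C4. On these points it is stronger than the chosen route, which needs an enolate oxidation, an enol triflate reduction and a separate homologation of C1.
- Against it: all of ring B (the quaternary C4a ether, C6, C8), the C4 carbinol centre and a defined propenyl geometry must be assembled first. The bicyclic transition state is necessarily boat-like and forms a bond next to the fully substituted C4a. After decarboxylation, C1 is fixed by protonation of an ester enol, the very centre where approach from the open face gives the wrong epimer.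
- Comparison: the chosen cycloaddition makes ring B, two C–C bonds and three stereocentres in one catalytic step from two one-step building blocks, and pays with more functional-group work on ring A.

**Alternative 2:** The cuts are C5–C6 and C6–C7, so that ring B is closed last on a finished ring A by a one-carbon bis-nucleophile, dimethyl malonate 22.
- Forward step: the precursor of A2 holds a spiro-oxirane at C4a, whose CH2 is C5, and a sulfonate at C7 on the chain that hangs from C8a. The malonate anion opens the oxirane at C5 and releases the tertiary C4a alkoxide; the regenerated malonate anion then displaces the C7 sulfonate (6-exo-tet), giving the geminal diester A2.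
- For it: the C4a hydroxyl comes with the configuration of the oxirane and needs no oxidation at a ring-fusion carbon, C3=C4 is there from the start, and C1 arrives as a protected hydroxymethyl group of defined configuration. On the C4a oxygen this plan is clearly stronger.
- Against it: the oxirane is a vinyl oxirane, so SN2' attack of the soft nucleophile at C3 competes with attack at the neopentyl-like C5. Ring A with C1, C2, C8a and the C8 methyl centre must be made beforehand without help from the annulation. C6 must still be set afterwards by loss of one ester and protonation.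
- Comparison: the key step makes two bonds of ring B but no stereocentre (C6 is not stereogenic in A2), against two bonds and three stereocentres under catalyst control.

**Alternative 3:** The cut is C4a–C5, read as a retro-oxy-Cope step.
- Forward step: the precursor of A3 is a bicyclo[2.2.2]octenol that is a 3-hydroxy-1,5-diene. Deprotonation of the tertiary alcohol at C7 starts an anionic [3,3] shift that breaks the C3–C7 bond and joins the vinyl terminus C5 to the silyloxy-substituted alkene carbon C4a. This closes ring B, leaves C3=C4 and unveils a C7 ketone: the cis-decalin-7-one A3.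
- For it: the cis ring fusion, the quaternary C4a–O centre and the position of the alkene all come from one stereospecific rearrangement of a rigid bicycle. For the C4a oxygen and the alkene it is stronger than the chosen route.
- Against it: the new bond is made to a fully substituted enol ether carbon. The C7 ketone has no counterpart in the target and must be removed. C6 carries a protected hydroxymethyl group two oxidation levels from the acid. The bicyclic precursor needs its own cycloaddition and a face-selective vinyl addition, and alkoxide conditions beside two silyl ethers invite silyl migration.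
- Comparison: the chosen route reaches the same cis-decalin without extraneous oxygen, with C6 functionalised at the right carbon by the diene, and with absolute configuration fixed by a catalyst.

Key step: step 3

Assumption: the enantiomers of the oxazaborolidine (step 3) and of the phosphoramidite (step 17) written below are taken to give the configurations drawn; if the sense of induction is the opposite, the mirror-image catalyst or ligand is used and nothing else changes.

## Route

Step 1
Reactants: 1 4-methoxy-2-methylphenol
Product: 2 4,4-dimethoxy-2-methylcyclohexa-2,5-dien-1-one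
Conditions: PhI(OAc)2, MeOH, 0 °C
Reagents that add atoms: methanol, CO
Why: Oxidative dearomatisation; the hypervalent iodine reagent oxidises the phenol to a phenoxenium-type species that methanol captures para to the oxygen, where the methoxy group already sits, giving the quinone monoketal.

Step 2
Reactants: 3 (E)-pent-3-en-2-one
Product: 4 (E)-2-(triisopropylsilyloxy)penta-1,3-diene
Conditions: iPr3SiOTf, Et3N, Et2O, 0 °C → rt
Reagents that add atoms: triisopropylsilyl trifluoromethanesulfonate, CC(C)[Si](OS(=O)(=O)C(F)(F)F)(C(C)C)C(C)C
Why: Soft enolisation; O-silylation and removal of a methyl proton by the amine give the cross-conjugated 2-silyloxydiene, and the (E)-alkene is not touched.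

Step 3
Reactants: 2 4,4-dimethoxy-2-methylcyclohexa-2,5-dien-1-one; 4 (E)-2-(triisopropylsilyloxy)penta-1,3-diene
Product: 5 cis-fused adduct (C1 ketone, C2-methyl enone, C4 dimethyl ketal, C6 silyl enol ether, C8 methyl on the upper face, H-4a and H-8a on the lower face)
Conditions: (S)-3,3-diphenyl-1-(o-tolyl)tetrahydro-1H,3H-pyrrolo[1,2-c][1,3,2]oxazaborole (20 mol %), HNTf2 (20 mol %), CH2Cl2, −78 → −40 °C
Reagents that add atoms: none
Why: Catalytic enantioselective Diels–Alder reaction, the closest known type being the oxazaborolidinium-catalysed cycloaddition of quinones and quinone monoketals with 2-silyloxydienes. The cationic boron binds the only free carbonyl of 2 (the future C1) on the side of the unsubstituted alkene and lowers the LUMO of that alkene; the ketal masks the second carbonyl, so there is one binding site and the adduct cannot aromatise. The [4+2] addition is concerted and asynchronous: the CH2 terminus of 4, which has the largest HOMO coefficient, bonds first to the β-carbon (C4a–C5) and the methyl-bearing terminus then closes C8–C8a, the 1-methyl and 2-silyloxy groups of the diene directing the same regiochemistry. Ring B is closed by this intermolecular suprafacial cycloaddition as a cyclohexene, cis-fused because both bonds form on one face of the ring alkene. C4a and C8a are set by that suprafacial addition, C8 by the endo transition state (the (E)-methyl group ends cis to the C8a–C1 bond), and the absolute configuration of all three by the face of the dienophile that the aryl group of the catalyst leaves open. The step needs site selectivity (the C2 methyl makes the other alkene more hindered and less electrophilic), regioselectivity, endo selectivity and enantioface selectivity (the last two from the carbonyl-bound catalyst).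

Step 4
Reactants: 5 cis-fused adduct
Product: 6 C6 enol triflate of the adduct (C6=C7 retained)
Conditions: CsF, PhNTf2, DME, rt; aq. NH4Cl
Reagents that add atoms: N-phenylbis(trifluoromethanesulfonimide), O=S(=O)(N(c1ccccc1)S(=O)(=O)C(F)(F)F)C(F)(F)F
Why: Fluoride cleaves the Si–O bond and the caesium enolate is O-sulfonylated by PhNTf2 as it forms, so the enol triflate keeps the C6=C7 position; the ketal and the enone are inert to CsF.

Step 5
Reactants: 6 C6 enol triflate
Product: 7 C6 2-(trimethylsilyl)ethyl ester of the C6=C7 alkene (enone and ketal unchanged)
Conditions: Pd(OAc)2 (5 mol %), PPh3 (10 mol %), CO (1 atm), Me3SiCH2CH2OH, iPr2NEt, DMF, 50 °C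
Reagents that add atoms: carbon monoxide, [C-]#[O+]; 2-(trimethylsilyl)ethanol, C[Si](C)(C)CCO
Why: Palladium-catalysed alkoxycarbonylation: oxidative addition of zerovalent palladium into the C–OTf bond, CO insertion and alcoholysis of the acyl palladium give the conjugated ester. The 2-(trimethylsilyl)ethyl ester is chosen because fluoride removes it late without base-mediated hydrolysis.

Step 6
Reactants: 7 unsaturated ester enone
Product: 8 saturated keto ester (C2 methyl and C6 ester on the upper face, C4 dimethyl ketal, cis-fused)
Conditions: H2 (1 atm), 10% Pd/C, EtOAc, pyridine (trace), rt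
Reagents that add atoms: none
Why: Heterogeneous hydrogenation of both conjugated alkenes; hydrogen is delivered to the convex lower face of the cis-fused bicycle, opposite the C8 methyl, which sets C2 (methyl up) and C6 (ester cis to the C8 methyl). A trace of pyridine suppresses hydrogenolysis of the allylic ketal.

Step 7
Reactants: 8 saturated keto ester
Product: 9 C1-methylene compound
Conditions: Zn, CH2Br2, TiCl4, THF, −40 → 5 °C; then 8, CH2Cl2, rt
Reagents that add atoms: dibromomethane, BrCBr
Why: Takai–Lombardo methylenation; the zinc/titanium methylene reagent is not basic, so C2 and C8a beside the hindered ketone are not epimerised, and it leaves the ester and the ketal alone.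

Step 8
Reactants: 9 C1-methylene ketal
Product: 10 C4 ketone
Conditions: PPTS, acetone/H2O, 40 °C
Reagents that add atoms: water, O
Why: Acid-catalysed ketal hydrolysis frees the C4 ketone; the 1,1-disubstituted alkene and the ester are stable to PPTS, and the now enolisable C4a is planarised in the next step.

Step 9
Reactants: 10 C4 ketone
Product: 11 triethylsilyl enol ether across C4=C4a
Conditions: Et3SiOTf, Et3N, CH2Cl2, 0 °C → rt
Reagents that add atoms: triethylsilyl trifluoromethanesulfonate, CC[Si](CC)(CC)OS(=O)(=O)C(F)(F)F
Why: Silylation under equilibrating conditions gives the more substituted enol ether, the thermodynamic regioisomer of a 1-decalone-type ketone; the ester is not enolised under these conditions.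

Step 10
Reactants: 11 silyl enol ether
Product: 13 C1 spiro-oxirane of the C4a-silyloxy C4 ketone (both new oxygens on the lower face), via silyloxy ketone 12 (not isolated)
Conditions: mCPBA (2.3 equiv), NaHCO3, CH2Cl2, −20 → 0 °C
Reagents that add atoms: 3-chloroperoxybenzoic acid, O=C(OO)c1cccc(Cl)c1
Why: Rubottom oxidation followed by Prilezhaev epoxidation in one flask: the peracid first attacks the electron-rich enol ether on the face of the C8a hydrogen (anti to C8), and 1,4-silyl migration gives 12 with the cis ring fusion. The second equivalent epoxidises the exocyclic alkene from the same face, because axial approach to C1 from the upper face is blocked by the axial C5, so the oxirane oxygen is cis to the C8a hydrogen.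

Step 11
Reactants: 13 spiro-oxirane
Product: 15 C1 hydroxymethyl compound (CH2OH on the lower face), via aldehyde 14 (not isolated)
Conditions: BF3·OEt2 (0.3 equiv), CH2Cl2, −78 °C; then Et3N; then NaBH4, MeOH, −78 °C
Reagents that add atoms: none
Why: Meinwald rearrangement: BF3 opens the oxirane at the tertiary C1–O bond and a hydride migrates from the CH2 carbon to C1 anti to the departing oxygen, so the formyl group takes the place of the oxygen on the lower face and the C1 hydrogen arrives on the upper face. NaBH4 reduces 14 in the flask before it can epimerise, and the hindered α-silyloxy ketone is left at −78 °C.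

Step 12
Reactants: 15 primary alcohol
Product: 16 bis(triethylsilyl) ether C4 ketone
Conditions: Et3SiCl, imidazole, DMAP (cat.), CH2Cl2, 0 °C → rt
Reagents that add atoms: chlorotriethylsilane, CC[Si](Cl)(CC)CC
Why: Routine silylation of the primary alcohol, needed because its alkoxide would compete in the next step.

Step 13
Reactants: 16 C4 ketone
Product: 17 C4 enol triflate (C3=C4)
Conditions: KN(SiMe3)2, THF, −78 °C; then PhNTf2; aq. NH4Cl
Reagents that add atoms: N-phenylbis(trifluoromethanesulfonimide), O=S(=O)(N(c1ccccc1)S(=O)(=O)C(F)(F)F)C(F)(F)F
Why: The ketone can enolise only toward C3 because C4a is quaternary, and the potassium enolate is O-triflated; ketone deprotonation outpaces that of the ester at −78 °C.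

Step 14
Reactants: 17 enol triflate
Product: 18 C3=C4 alkene (C1 CH2OSiEt3, C4a OSiEt3, C6 ester)
Conditions: Pd(OAc)2 (5 mol %), PPh3 (10 mol %), HCO2H, Bu3N, DMF, 60 °C
Reagents that add atoms: none
Why: Palladium-catalysed formate reduction of the enol triflate: oxidative addition, exchange of triflate for formate, loss of CO2 and C–H reductive elimination give the alkene; zerovalent palladium does not ionise the allylic silyl ether.

Step 15
Reactants: 18 bis(triethylsilyl) ether
Product: 19 C1 aldehyde (formyl on the lower face, C4a OSiEt3 kept)
Conditions: (COCl)2, DMSO, CH2Cl2, −78 → −30 °C; then Et3N, −78 → 0 °C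
Reagents that add atoms: none
Why: Swern oxidation applied to the silyl ether: the chlorosulfonium salt cleaves the primary triethylsilyl ether and oxidises it to the aldehyde in one operation, while the tertiary silyl ether is untouched. Low temperature and immediate use guard the C1 configuration.

Step 16
Reactants: 20 (E)-oct-2-en-1-ol
Product: 21 methyl (E)-oct-2-en-1-yl carbonate
Conditions: ClCO2Me, pyridine, CH2Cl2, 0 °C
Reagents that add atoms: methyl chloroformate, COC(=O)Cl
Why: Acylation of the allylic alcohol; the carbonate is the leaving group for the iridium step.

Step 17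
Reactants: 21 methyl (E)-oct-2-en-1-yl carbonate; 22 dimethyl malonate
Product: 23 dimethyl 2-[(3S)-oct-1-en-3-yl]propanedioate
Conditions: [Ir(cod)Cl]2 (2 mol %), (R,R,R)-O,O'-(1,1'-binaphthyl-2,2'-diyl)-N,N-bis(1-phenylethyl)phosphoramidite (4 mol %), TBD (8 mol %), THF, rt
Reagents that add atoms: none
Why: Iridium-catalysed asymmetric allylic alkylation: the malonate attacks the phosphoramidite–iridium allyl complex at its substituted terminus, giving the branched product and setting the side-chain stereocentre under ligand control. The methoxide released from the carbonate serves as the base.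

Step 18
Reactants: 23 dimethyl 2-[(3S)-oct-1-en-3-yl]propanedioate; 24 2-chloro-N-(4-methoxybenzyl)acetamide
Product: 26 methyl 1-(4-methoxybenzyl)-3-[(3S)-oct-1-en-3-yl]-2,5-dioxopyrrolidine-3-carboxylate, via amide diester 25 (not isolated)
Conditions: NaH, DMF, 0 °C; 24, NaI (cat.), rt → 60 °C
Reagents that add atoms: none
Why: Malonate alkylation by the α-chloro amide (SN2, iodide catalysis), then attack of the amide nitrogen on one ester closes the imide. The new quaternary ring carbon forms as a mixture, which does not matter.

Step 19
Reactants: 26 imide ester
Product: 27 1-(4-methoxybenzyl)-3-[(3S)-oct-1-en-3-yl]pyrrolidine-2,5-dione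
Conditions: LiCl, H2O, DMSO, 140 °C
Reagents that add atoms: none
Why: Krapcho dealkoxycarbonylation: chloride demethylates the ester geminal to an imide carbonyl and the carboxylate loses CO2. The side-chain stereocentre is β to the carbonyls and not acidic; the ring carbon becomes sp2 in the end.

Step 20
Reactants: 19 C1 aldehyde; 27 1-(4-methoxybenzyl)-3-[(3S)-oct-1-en-3-yl]pyrrolidine-2,5-dione
Product: 28 aldol adduct (secondary alcohol between decalin C1 and the imide ring)
Conditions: 27, LiN(SiMe3)2, THF, −78 °C; then 19, −78 °C; aq. NH4Cl
Reagents that add atoms: none
Why: Aldol addition: the base removes a proton from the unsubstituted CH2 of the imide (the kinetic, less hindered site), and the lithium enolate adds to the aldehyde at −78 °C faster than it can enolise it or attack the ester. The three new stereocentres are all removed later.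

Step 21
Reactants: 28 aldol adduct
Product: 29 N-unsubstituted aldol adduct
Conditions: (NH4)2Ce(NO3)6 (3 equiv), MeCN/H2O (4:1), 0 °C
Reagents that add atoms: none
Why: Oxidative debenzylation by tetravalent cerium (single-electron oxidation of the anisyl ring, loss of the benzylic proton, hydrolysis of the N-acyliminium ion). It is placed here because the later β-keto imide and the acylmaleimide would not tolerate it; loss of the tertiary silyl ether in the acidic medium would be of no consequence.

Step 22
Reactants: 29 N-unsubstituted aldol adduct
Product: 30 β-keto imide
Conditions: 1,1,1-triacetoxy-1,1-dihydro-1,2-benziodoxol-3(1H)-one (DMP, 1.2 equiv), CH2Cl2, 0 °C → rt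
Reagents that add atoms: none
Why: Periodinane oxidation of the secondary alcohol to the ketone under neutral conditions; a small excess and short time avoid oxidation of the resulting β-dicarbonyl.

Step 23
Reactants: 30 β-keto imide
Product: 31 hydroxy acid β-keto imide (free C4a hydroxyl and C6 carboxylic acid)
Conditions: Bu4NF (5 equiv), THF, 0 °C → rt; dilute HCl to pH 3
Reagents that add atoms: none
Why: Fluoride cleaves the tertiary silyl ether and fragments the 2-(trimethylsilyl)ethyl ester (attack at silicon, loss of ethene) to the carboxylate. The β-keto imide is present as its enolate and protected by it, and the side-chain methine is not acidic at this stage.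

Step 24
Reactants: 31 hydroxy acid β-keto imide
Product: 33 CNP0326775.3, via selenide 32 (not isolated)
Conditions: PhSeCl, pyridine, CH2Cl2, 0 °C; then NaIO4, THF/H2O, 0 °C
Reagents that add atoms: none
Why: α-Selenenylation of the enolised β-keto imide at the acyl-bearing ring carbon (anti to the neighbouring side chain), oxidation to the selenoxide and syn elimination with the adjacent ring hydrogen give the maleimide double bond without base. The now acidic side-chain stereocentre and C1 are therefore not disturbed.

## Compound list

1 | 4-methoxy-2-methylphenol | COc1ccc(O)c(C)c1 | starting material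
2 | 4,4-dimethoxy-2-methylcyclohexa-2,5-dien-1-one | COC1(OC)C=CC(=O)C(C)=C1 | intermediate
3 | (E)-pent-3-en-2-one | C/C=C/C(C)=O | starting material
4 | (E)-2-(triisopropylsilyloxy)penta-1,3-diene | C=C(O[Si](C(C)C)(C(C)C)C(C)C)/C=C/C | intermediate
5 | (4aR,8S,8aS)-4,4-dimethoxy-2,8-dimethyl-6-(triisopropylsilyloxy)-4a,5,8,8a-tetrahydronaphthalen-1(4H)-one (cis-fused, C8 methyl trans to H-8a) | O=C1C(C)=CC(OC)(OC)[C@@H]2CC(O[Si](C(C)C)(C(C)C)C(C)C)=C[C@H](C)[C@H]12 | intermediate
6 | C6 enol triflate of 5 (C6=C7; C1 enone, C4 dimethyl ketal, configuration as 5) | O=C1C(C)=CC(OC)(OC)[C@@H]2CC(OS(=O)(=O)C(F)(F)F)=C[C@H](C)[C@H]12 | intermediate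
7 | 2-(trimethylsilyl)ethyl ester at C6 of the C6=C7 alkene (C1 enone, C4 dimethyl ketal, configuration as 5) | O=C1C(C)=CC(OC)(OC)[C@@H]2CC(C(=O)OCC[Si](C)(C)C)=C[C@H](C)[C@H]12 | intermediate
8 | cis-fused C1 ketone, C4 dimethyl ketal, C6 2-(trimethylsilyl)ethyl ester; C2 methyl, C6 ester and C8 methyl on the upper face, H-4a and H-8a on the lower face | O=C1[C@H](C)CC(OC)(OC)[C@@H]2C[C@H](C(=O)OCC[Si](C)(C)C)C[C@H](C)[C@H]12 | intermediate
9 | as 8 with C1=CH2 in place of the ketone | C=C1[C@H](C)CC(OC)(OC)[C@@H]2C[C@H](C(=O)OCC[Si](C)(C)C)C[C@H](C)[C@H]12 | intermediate
10 | C1-methylene C4 ketone (cis-fused, C6 ester) | C=C1[C@H](C)CC(=O)[C@@H]2C[C@H](C(=O)OCC[Si](C)(C)C)C[C@H](C)[C@H]12 | intermediate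
11 | triethylsilyl enol ether across C4=C4a (C1 methylene, C6 ester) | C=C1[C@H](C)CC(O[Si](CC)(CC)CC)=C2C[C@H](C(=O)OCC[Si](C)(C)C)C[C@H](C)[C@H]12 | intermediate
12 | C4 ketone with C4a triethylsilyloxy group on the lower face (cis-fused), C1 methylene | C=C1[C@H](C)CC(=O)[C@]2(O[Si](CC)(CC)CC)C[C@H](C(=O)OCC[Si](C)(C)C)C[C@H](C)[C@H]12 | intermediate
13 | as 12 with a spiro-oxirane at C1, oxirane oxygen on the lower face | C1O[C@]12[C@H](C)CC(=O)[C@]3(O[Si](CC)(CC)CC)C[C@H](C(=O)OCC[Si](C)(C)C)C[C@H](C)[C@H]23 | intermediate
14 | C1 formyl compound (formyl on the lower face, trans to the C2 methyl), C4 ketone, C4a silyl ether | O=C[C@H]1[C@H](C)CC(=O)[C@]2(O[Si](CC)(CC)CC)C[C@H](C(=O)OCC[Si](C)(C)C)C[C@H](C)[C@H]12 | intermediate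
15 | C1 hydroxymethyl compound (lower face), C4 ketone, C4a silyl ether | OC[C@H]1[C@H](C)CC(=O)[C@]2(O[Si](CC)(CC)CC)C[C@H](C(=O)OCC[Si](C)(C)C)C[C@H](C)[C@H]12 | intermediate
16 | C1 (triethylsilyloxy)methyl, C4a triethylsilyloxy C4 ketone | CC[Si](CC)(CC)OC[C@H]1[C@H](C)CC(=O)[C@]2(O[Si](CC)(CC)CC)C[C@H](C(=O)OCC[Si](C)(C)C)C[C@H](C)[C@H]12 | intermediate
17 | C4 enol triflate of 16 (C3=C4) | CC[Si](CC)(CC)OC[C@H]1[C@H](C)C=C(OS(=O)(=O)C(F)(F)F)[C@]2(O[Si](CC)(CC)CC)C[C@H](C(=O)OCC[Si](C)(C)C)C[C@H](C)[C@H]12 | intermediate
18 | C3=C4 alkene with C1 (triethylsilyloxy)methyl, C4a triethylsilyloxy, C6 2-(trimethylsilyl)ethyl ester | CC[Si](CC)(CC)OC[C@H]1[C@H](C)C=C[C@]2(O[Si](CC)(CC)CC)C[C@H](C(=O)OCC[Si](C)(C)C)C[C@H](C)[C@H]12 | intermediate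
19 | C1 aldehyde of the C3=C4 decalin (formyl lower face, C4a triethylsilyloxy, C6 ester) | O=C[C@H]1[C@H](C)C=C[C@]2(O[Si](CC)(CC)CC)C[C@H](C(=O)OCC[Si](C)(C)C)C[C@H](C)[C@H]12 | intermediate
20 | (E)-oct-2-en-1-ol | CCCCC/C=C/CO | starting material
21 | methyl (E)-oct-2-en-1-yl carbonate | CCCCC/C=C/COC(=O)OC | intermediate
22 | dimethyl malonate | COC(=O)CC(=O)OC | starting material
23 | dimethyl 2-[(3S)-oct-1-en-3-yl]propanedioate | C=C[C@H](CCCCC)C(C(=O)OC)C(=O)OC | intermediate
24 | 2-chloro-N-(4-methoxybenzyl)acetamide | ClCC(=O)NCc1ccc(OC)cc1 | starting material
25 | dimethyl 2-{2-[(4-methoxybenzyl)amino]-2-oxoethyl}-2-[(3S)-oct-1-en-3-yl]propanedioate | C=C[C@H](CCCCC)C(CC(=O)NCc1ccc(OC)cc1)(C(=O)OC)C(=O)OC | intermediate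
26 | methyl 1-(4-methoxybenzyl)-3-[(3S)-oct-1-en-3-yl]-2,5-dioxopyrrolidine-3-carboxylate (ring C3 as a mixture) | C=C[C@H](CCCCC)C1(C(=O)OC)CC(=O)N(Cc2ccc(OC)cc2)C1=O | intermediate
27 | 1-(4-methoxybenzyl)-3-[(3S)-oct-1-en-3-yl]pyrrolidine-2,5-dione (ring C3 as a mixture) | C=C[C@H](CCCCC)C1CC(=O)N(Cc2ccc(OC)cc2)C1=O | intermediate
28 | aldol adduct: N-(4-methoxybenzyl)succinimide bearing the (3S)-oct-1-en-3-yl group and, on the neighbouring ring carbon, the hydroxy(decalin-1-yl)methyl group (decalin as in 19; carbinol and ring carbons as mixtures) | C=C[C@H](CCCCC)C1C(C(O)[C@H]2[C@H](C)C=C[C@]3(O[Si](CC)(CC)CC)C[C@H](C(=O)OCC[Si](C)(C)C)C[C@H](C)[C@H]23)C(=O)N(Cc2ccc(OC)cc2)C1=O | intermediate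
29 | N-unsubstituted aldol adduct (as 28 without the 4-methoxybenzyl group) | C=C[C@H](CCCCC)C1C(C(O)[C@H]2[C@H](C)C=C[C@]3(O[Si](CC)(CC)CC)C[C@H](C(=O)OCC[Si](C)(C)C)C[C@H](C)[C@H]23)C(=O)NC1=O | intermediate
30 | β-keto imide: 3-(decalin-1-ylcarbonyl)-4-[(3S)-oct-1-en-3-yl]pyrrolidine-2,5-dione with C4a triethylsilyloxy and C6 2-(trimethylsilyl)ethyl ester | C=C[C@H](CCCCC)C1C(C(=O)[C@H]2[C@H](C)C=C[C@]3(O[Si](CC)(CC)CC)C[C@H](C(=O)OCC[Si](C)(C)C)C[C@H](C)[C@H]23)C(=O)NC1=O | intermediate
31 | β-keto imide with free C4a hydroxyl and C6 carboxylic acid | C=C[C@H](CCCCC)C1C(C(=O)[C@H]2[C@H](C)C=C[C@]3(O)C[C@H](C(=O)O)C[C@H](C)[C@H]23)C(=O)NC1=O | intermediate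
32 | 3-phenylselanyl derivative of 31 (selenium on the acyl-bearing ring carbon) | C=C[C@H](CCCCC)C1C([Se]c2ccccc2)(C(=O)[C@H]2[C@H](C)C=C[C@]3(O)C[C@H](C(=O)O)C[C@H](C)[C@H]23)C(=O)NC1=O | intermediate
33 | CNP0326775.3: (1S,2R,4aR,6R,8S,8aR)-4a-hydroxy-2,8-dimethyl-1-({2,5-dioxo-4-[(3S)-oct-1-en-3-yl]-2,5-dihydro-1H-pyrrol-3-yl}carbonyl)-1,2,4a,5,6,7,8,8a-octahydronaphthalene-6-carboxylic acid (decalin locants as used in the text) | C=C[C@H](CCCCC)C1=C(C(=O)[C@H]2[C@H](C)C=C[C@]3(O)C[C@H](C(=O)O)C[C@H](C)[C@H]23)C(=O)NC1=O | target

## Step count and least certain steps

Total: 24 steps. Longest linear sequence: 19 steps (steps 1, 3 to 15 and 20 to 24); the side-chain branch (steps 16 to 19) joins at step 20.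

**Step 3 (key step).**
- Risk: the strongly acidic catalyst may protodesilylate diene 4 or ionise the ketal of 2 before cycloaddition, and the terminal methyl group of the diene may collide with the aryl group of the catalyst, eroding endo and enantioface selectivity.
- Fallback: 2 and 4 are combined thermally (toluene, 80 °C), which should give the racemic endo adduct. The enantiomers are then separated by preparative chromatography on a chiral stationary phase. The fallback sets out from 2 and 4 and returns at 5; the enantiomer of adduct 5 F1 is discarded.

**Step 4.**
- Risk: the transient caesium enolate sits in a molecule that also holds an enone and an acidic C8a hydrogen. Transannular Michael addition to C3, or proton transfer with epimerisation at C8a (loss of the cis fusion), may compete with O-triflation.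
- Fallback: the carbonyl groups are removed before fluoride is used, setting out from 5 and returning at 9.
  - Conjugate reduction of the enone with [(Ph3P)CuH]6 gives the saturated C1 ketone with the silyl enol ether intact F2.
  - Takai–Lombardo methylenation gives its C1-methylene derivative F3.
  - CsF/PhNTf2 gives the C6 enol triflate F4, and carbonylation as in step 5 gives the unsaturated 2-(trimethylsilyl)ethyl ester F5.
  - Copper hydride conjugate reduction of F5 (catalytic [(Ph3P)CuH]6, a silane, t-BuOH), which leaves the 1,1-disubstituted alkene alone, gives 9.

**Step 10.**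
- Risk: poor facial selectivity in the epoxidation of the exocyclic alkene. The flanking substituents at C2 and C8a are both on the upper face but equatorial, so the peracid may attack from above; this would end as the wrong C1 epimer. Incomplete regiocontrol in 11 would in addition lead to oxidation at C3.

**Step 11.**
- Risk: loss of stereospecificity if the C1 cation is long-lived (hydride shift to either face), elimination to an allylic alcohol, or epimerisation of 14 before it is reduced.
- Fallback: equilibration and recycling, setting out from 15 contaminated with its epimer and returning at 15. The C1-epimeric alcohol F6 is separated, oxidised with the periodinane to the C1-epimeric aldehyde F7, equilibrated with DBU through the enol, reduced with NaBH4 and separated again.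

**Step 21.**
- Risk: slow oxidative cleavage, because an imide nitrogen assists the benzylic oxidation poorly; oxidation of the alkenes or the secondary alcohol may then compete.
- Fallback: no nitrogen protecting group is used, setting out from 23 and returning at 29.
  - Alkylation of 23 with 2-chloroacetamide and ring closure give the N-unsubstituted imide ester F8.
  - Dealkoxycarbonylation gives the N-unsubstituted succinimide F9.
  - Its N,C-dilithio derivative (two equivalents of LiN(iPr)2) is added to 19 to give 29 directly.

**Step 24.**
- Risk: addition of the selenium electrophile to the two alkenes (or selenolactonisation with the free acid), and a slow syn elimination if selenenylation occurs cis to the side chain.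
- Fallback: 31 is dehydrogenated directly with DDQ in dioxane at room temperature, a hydride abstraction from the enol that needs no electrophilic selenium. It sets out from 31 and returns at 33 and makes no new compound.

## Further compounds

F1 | step 3 | enantiomer of adduct 5 | O=C1C(C)=CC(OC)(OC)[C@H]2CC(O[Si](C(C)C)(C(C)C)C(C)C)=C[C@@H](C)[C@@H]12
F2 | step 4 | saturated C1 ketone with the silyl enol ether intact (C2 methyl on the upper face, C4 dimethyl ketal) | O=C1[C@H](C)CC(OC)(OC)[C@@H]2CC(O[Si](C(C)C)(C(C)C)C(C)C)=C[C@H](C)[C@H]12
F3 | step 4 | C1-methylene derivative of F2 | C=C1[C@H](C)CC(OC)(OC)[C@@H]2CC(O[Si](C(C)C)(C(C)C)C(C)C)=C[C@H](C)[C@H]12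
F4 | step 4 | C6 enol triflate of the C1-methylene ketal | C=C1[C@H](C)CC(OC)(OC)[C@@H]2CC(OS(=O)(=O)C(F)(F)F)=C[C@H](C)[C@H]12
F5 | step 4 | unsaturated 2-(trimethylsilyl)ethyl ester (C6=C7) of the C1-methylene ketal | C=C1[C@H](C)CC(OC)(OC)[C@@H]2CC(C(=O)OCC[Si](C)(C)C)=C[C@H](C)[C@H]12
F6 | step 11 | C1 epimer of alcohol 15 | OC[C@@H]1[C@H](C)CC(=O)[C@]2(O[Si](CC)(CC)CC)C[C@H](C(=O)OCC[Si](C)(C)C)C[C@H](C)[C@H]12
F7 | step 11 | C1 epimer of aldehyde 14 | O=C[C@@H]1[C@H](C)CC(=O)[C@]2(O[Si](CC)(CC)CC)C[C@H](C(=O)OCC[Si](C)(C)C)C[C@H](C)[C@H]12
F8 | step 21 | methyl 3-[(3S)-oct-1-en-3-yl]-2,5-dioxopyrrolidine-3-carboxylate | C=C[C@H](CCCCC)C1(C(=O)OC)CC(=O)NC1=O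
F9 | step 21 | 3-[(3S)-oct-1-en-3-yl]pyrrolidine-2,5-dione | C=C[C@H](CCCCC)C1CC(=O)NC1=O
F0 | step 24 | none | none
A1 | alternative 1 | cis-decalin C1 tert-butyl ester with C4a triethylsilyl ether, C3=C4 and C6 methyl ester | CC(C)(C)OC(=O)[C@@H]1[C@H]2[C@@H](C)C[C@@H](C(=O)OC)C[C@@]2(O[Si](CC)(CC)CC)C=C[C@H]1C
A2 | alternative 2 | cis-decalin with C1 (tert-butyldimethylsilyloxy)methyl, free C4a hydroxyl and geminal C6 dimethyl ester | CC(C)(C)[Si](C)(C)OC[C@@H]1[C@H]2[C@@H](C)CC(C(=O)OC)(C(=O)OC)C[C@@]2(O)C=C[C@H]1C
A3 | alternative 3 | cis-decalin-7-one with C4a triisopropylsilyl ether, C6 (4-methoxybenzyloxy)methyl and C1 (tert-butyldiphenylsilyloxy)methyl | CC(C)(C)[Si](c1ccccc1)(c1ccccc1)OC[C@@H]1[C@H]2[C@@H](C)C(=O)[C@@H](COCc3ccc(OC)cc3)C[C@@]2(O[Si](C(C)C)(C(C)C)C(C)C)C=C[C@H]1C
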